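**Retrosynthetic overview**
1. The (E)-enal is made last, by a two-carbon Wittig homologation of benzodioxane carbaldehyde 8.
2. The dioxane ring of 8 is closed at the benzylic C–O bond of open-chain aryl ether 6 by an anodic dehydrogenative C–H/O–H coupling; the benzylic stereocentre is set trans to the existing CH(CH3)–O centre.
3. Ether 6 comes from secondary alcohol 4 and 5-hydroxyvanillin by Mitsunobu etherification with inversion.
4. Alcohol 4 comes from (R)-propylene oxide, the only source of chirality, and the 3,4,5-trimethoxyphenyl Grignard reagent.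
5. Ring order: both benzene rings are bought; the 1,4-dioxane ring is the only ring formed (step 3).

Assumption: the target is the trans-(2S,3S) isomer as drawn, and compounds 1, 2, 5 and 9 are taken as commercial (2 as its THF solution).

**Step 1**
Reactants: 1 (2R)-2-methyloxirane ((R)-propylene oxide); 2 3,4,5-trimethoxyphenylmagnesium bromide
Product: 4 (2R)-1-(3,4,5-trimethoxyphenyl)propan-2-ol, via bromomagnesium alkoxide 3 (not isolated)
Conditions: CuI (10 mol %), THF, −30 → 0 °C; then 1 M aq. HCl, 0 °C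
Reagents that add atoms: none
Why: CuI-catalysed Grignard opening of a terminal epoxide is an SN2 attack at the unsubstituted CH2, so the stereocentre of 1 is not touched and is carried into 4 as (R).

**Step 2**
Reactants: 4 (2R)-1-(3,4,5-trimethoxyphenyl)propan-2-ol; 5 3,4-dihydroxy-5-methoxybenzaldehyde (5-hydroxyvanillin)
Product: 6 3-hydroxy-5-methoxy-4-{[(2S)-1-(3,4,5-trimethoxyphenyl)propan-2-yl]oxy}benzaldehyde
Conditions: PPh3 (1.5 equiv), DIAD (1.5 equiv), 5 (1.3 equiv), THF, 0 °C → rt
Reagents that add atoms: none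
Why: Mitsunobu etherification, in which the 4-OH of 5 (para to the formyl group and clearly the more acidic phenol) is the one deprotonated by the betaine and displaces the oxyphosphonium of 4 by SN2 with inversion, turning (R) into the (S) aryl ether.

**Step 3**
Reactants: 6 3-hydroxy-5-methoxy-4-{[(2S)-1-(3,4,5-trimethoxyphenyl)propan-2-yl]oxy}benzaldehyde
Product: 8 (2S,3S)-8-methoxy-2-methyl-3-(3,4,5-trimethoxyphenyl)-2,3-dihydro-1,4-benzodioxine-6-carbaldehyde, via benzylic cation 7 (not isolated)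
Conditions: undivided cell, graphite anode, Pt cathode, constant current 1 mA cm−2, 2.2 F mol−1, nBu4NPF6 (0.1 M), HFIP/CH2Cl2 1:4 (5 mM in 6), 0 °C, N2
Reagents that add atoms: none
Why: Proposed new method: anodic intramolecular dehydrogenative benzylic C(sp3)–H/phenol O–H coupling, in which the electron-rich trialkoxy ring A (estimated Ep about +1.3 V vs SCE) is oxidised before the formyl-deactivated ring B (its phenol further deactivated by hydrogen bonding to HFIP), the radical cation loses a benzylic proton to cathodically generated hexafluoroisopropoxide, the benzylic radical is oxidised again to the para-methoxy-stabilised cation 7, and the ortho-phenol closes the six-membered ring through a half-chair transition state with methyl and aryl both pseudo-equatorial, giving the trans (2S,3S) ring (the sense expected from acid-mediated SN1 closures of the corresponding benzylic alcohols) while protons are reduced to H2 at the cathode; the closest known reaction types are anodic benzylic C–H etherification and lactonisation of alkylarenes via arene radical cations and the DDQ-mediated cyclisation of 2-(3-arylpropyl)phenols to flavans, neither shown for closing a 1,4-benzodioxane nor with 1,2-induction from an aryloxy-bearing stereocentre.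

**Step 4**
Reactants: 8 (2S,3S)-8-methoxy-2-methyl-3-(3,4,5-trimethoxyphenyl)-2,3-dihydro-1,4-benzodioxine-6-carbaldehyde; 9 (triphenylphosphoranylidene)acetaldehyde
Product: 10 (2E)-3-[(2S,3S)-8-methoxy-2-methyl-3-(3,4,5-trimethoxyphenyl)-2,3-dihydro-1,4-benzodioxin-6-yl]prop-2-enal
Conditions: 9 (1.2 equiv), toluene, 80 °C
Reagents that add atoms: (triphenylphosphoranylidene)acetaldehyde, O=CC=P(c1ccccc1)(c1ccccc1)c1ccccc1
Why: Wittig olefination with the stabilised formylmethylene ylide gives the (E)-enal selectively, the cinnamaldehyde product is less electrophilic than the starting benzaldehyde so it reacts on only slowly, and the neutral conditions touch neither stereocentre.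

**Compound list**
1 | (2R)-2-methyloxirane ((R)-propylene oxide) | C[C@@H]1CO1 | starting material
2 | 3,4,5-trimethoxyphenylmagnesium bromide | COc1cc([Mg]Br)cc(OC)c1OC | starting material
3 | bromomagnesium (2R)-1-(3,4,5-trimethoxyphenyl)propan-2-olate | C[C@@H](O[Mg]Br)Cc1cc(OC)c(OC)c(OC)c1 | intermediate
4 | (2R)-1-(3,4,5-trimethoxyphenyl)propan-2-ol | C[C@@H](O)Cc1cc(OC)c(OC)c(OC)c1 | intermediate
5 | 3,4-dihydroxy-5-methoxybenzaldehyde (5-hydroxyvanillin) | COc1cc(C=O)cc(O)c1O | starting material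
6 | 3-hydroxy-5-methoxy-4-{[(2S)-1-(3,4,5-trimethoxyphenyl)propan-2-yl]oxy}benzaldehyde | C[C@H](Oc1c(O)cc(C=O)cc1OC)Cc1cc(OC)c(OC)c(OC)c1 | intermediate
7 | (2S)-2-(4-formyl-2-hydroxy-6-methoxyphenoxy)-1-(3,4,5-trimethoxyphenyl)propan-1-ylium (benzylic cation) | C[C@H](Oc1c(O)cc(C=O)cc1OC)[CH+]c1cc(OC)c(OC)c(OC)c1 | intermediate
8 | (2S,3S)-8-methoxy-2-methyl-3-(3,4,5-trimethoxyphenyl)-2,3-dihydro-1,4-benzodioxine-6-carbaldehyde | COc1cc([C@@H]2Oc3cc(C=O)cc(OC)c3O[C@H]2C)cc(OC)c1OC | intermediate
9 | (triphenylphosphoranylidene)acetaldehyde | O=CC=P(c1ccccc1)(c1ccccc1)c1ccccc1 | starting material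
10 | (2E)-3-[(2S,3S)-8-methoxy-2-methyl-3-(3,4,5-trimethoxyphenyl)-2,3-dihydro-1,4-benzodioxin-6-yl]prop-2-enal | COc1cc([C@@H]2Oc3cc(/C=C/C=O)cc(OC)c3O[C@H]2C)cc(OC)c1OC | target

**Step count**
Total steps: 4. Longest linear sequence: 4 steps (1 → 4 → 6 → 8 → 10).

**Three steps most likely to fail**

Step 3 (the proposed new anodic ring closure). The risks are biaryl homocoupling of the ring A radical cation, a second oxidation of 8 at its benzylic C–H, and loss of the neighbouring stereocentre by proton loss from cation 7. The fallback uses only known reaction types, sets out from Grignard reagent 2 and phenol 5, and comes back to the route at 8.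
- Commercial methyl (R)-lactate is heated with morpholine (neat, 85 °C) to give (2R)-2-hydroxy-1-(morpholin-4-yl)propan-1-one F3.
- Addition of 2 (2.5 equiv, THF, −20 → 0 °C, then 1 M HCl) stops at the ketone stage and gives (2R)-2-hydroxy-1-(3,4,5-trimethoxyphenyl)propan-1-one F4.
- Mitsunobu etherification of F4 with 5 (PPh3, DIAD, THF, 0 °C) proceeds with inversion to 3-hydroxy-5-methoxy-4-{[(2S)-1-oxo-1-(3,4,5-trimethoxyphenyl)propan-2-yl]oxy}benzaldehyde F5.
- NaBH4 (MeOH, 0 °C) reduces both carbonyl groups to 5-(hydroxymethyl)-2-{[(2S)-1-hydroxy-1-(3,4,5-trimethoxyphenyl)propan-2-yl]oxy}-3-methoxyphenol F6, as a mixture of carbinol epimers that does not matter.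
- Amberlyst-15 (CH2Cl2, rt, dilute) ionises the secondary benzylic alcohol and closes the ring under thermodynamic control to the trans compound [(2S,3S)-8-methoxy-2-methyl-3-(3,4,5-trimethoxyphenyl)-2,3-dihydro-1,4-benzodioxin-6-yl]methanol F7.
- MnO2 (CH2Cl2, rt) oxidises the benzylic alcohol of F7 back to aldehyde 8.

Step 2 (Mitsunobu on a free catechol). The risks are capture of the catechol by PPh3/DIAD as a cyclic dioxaphosphorane, some alkylation at the 3-OH, and elimination of 4 to the propenylarene. The fallback removes the second phenol, sets out from 4 and comes back at 6.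
- Mitsunobu etherification of 4 with commercial 5-bromovanillin (3-bromo-4-hydroxy-5-methoxybenzaldehyde; PPh3, DIAD, THF) gives, with the same inversion, 3-bromo-5-methoxy-4-{[(2S)-1-(3,4,5-trimethoxyphenyl)propan-2-yl]oxy}benzaldehyde F1.
- Miyaura borylation (B2pin2, Pd(dppf)Cl2, KOAc, dioxane, 90 °C) gives 3-methoxy-5-(4,4,5,5-tetramethyl-1,3,2-dioxaborolan-2-yl)-4-{[(2S)-1-(3,4,5-trimethoxyphenyl)propan-2-yl]oxy}benzaldehyde F2.
- Oxidation of the C–B bond with NaBO3·4H2O (THF/H2O, rt), which spares the aldehyde, gives phenol 6.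

Step 4 (formylmethylene Wittig). The risks are a second homologation to the dienal and incomplete conversion. The fallback goes through the ester oxidation level, sets out from 8 and comes back at 10.
- Horner–Wadsworth–Emmons reaction of 8 with triethyl phosphonoacetate (NaH, THF, 0 °C) gives ethyl (2E)-3-[(2S,3S)-8-methoxy-2-methyl-3-(3,4,5-trimethoxyphenyl)-2,3-dihydro-1,4-benzodioxin-6-yl]prop-2-enoate F8.
- iBu2AlH (CH2Cl2, −78 °C) reduces it to (2E)-3-[(2S,3S)-8-methoxy-2-methyl-3-(3,4,5-trimethoxyphenyl)-2,3-dihydro-1,4-benzodioxin-6-yl]prop-2-en-1-ol F9.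
- MnO2 (CH2Cl2, rt) oxidises the allylic alcohol F9 to enal 10.

**Further compounds**
F1 | step 2 | 3-bromo-5-methoxy-4-{[(2S)-1-(3,4,5-trimethoxyphenyl)propan-2-yl]oxy}benzaldehyde | C[C@H](Oc1c(Br)cc(C=O)cc1OC)Cc1cc(OC)c(OC)c(OC)c1
F2 | step 2 | 3-methoxy-5-(4,4,5,5-tetramethyl-1,3,2-dioxaborolan-2-yl)-4-{[(2S)-1-(3,4,5-trimethoxyphenyl)propan-2-yl]oxy}benzaldehyde | C[C@H](Oc1c(B2OC(C)(C)C(C)(C)O2)cc(C=O)cc1OC)Cc1cc(OC)c(OC)c(OC)c1
F3 | step 3 | (2R)-2-hydroxy-1-(morpholin-4-yl)propan-1-one | C[C@@H](O)C(=O)N1CCOCC1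
F4 | step 3 | (2R)-2-hydroxy-1-(3,4,5-trimethoxyphenyl)propan-1-one | C[C@@H](O)C(=O)c1cc(OC)c(OC)c(OC)c1
F5 | step 3 | 3-hydroxy-5-methoxy-4-{[(2S)-1-oxo-1-(3,4,5-trimethoxyphenyl)propan-2-yl]oxy}benzaldehyde | C[C@H](Oc1c(O)cc(C=O)cc1OC)C(=O)c1cc(OC)c(OC)c(OC)c1
F6 | step 3 | 5-(hydroxymethyl)-2-{[(2S)-1-hydroxy-1-(3,4,5-trimethoxyphenyl)propan-2-yl]oxy}-3-methoxyphenol (mixture of carbinol epimers) | C[C@H](Oc1c(O)cc(CO)cc1OC)C(O)c1cc(OC)c(OC)c(OC)c1
F7 | step 3 | [(2S,3S)-8-methoxy-2-methyl-3-(3,4,5-trimethoxyphenyl)-2,3-dihydro-1,4-benzodioxin-6-yl]methanol | COc1cc([C@@H]2Oc3cc(CO)cc(OC)c3O[C@H]2C)cc(OC)c1OC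
F8 | step 4 | ethyl (2E)-3-[(2S,3S)-8-methoxy-2-methyl-3-(3,4,5-trimethoxyphenyl)-2,3-dihydro-1,4-benzodioxin-6-yl]prop-2-enoate | COc1cc([C@@H]2Oc3cc(/C=C/C(=O)OCC)cc(OC)c3O[C@H]2C)cc(OC)c1OC
F9 | step 4 | (2E)-3-[(2S,3S)-8-methoxy-2-methyl-3-(3,4,5-trimethoxyphenyl)-2,3-dihydro-1,4-benzodioxin-6-yl]prop-2-en-1-ol | COc1cc([C@@H]2Oc3cc(/C=C/CO)cc(OC)c3O[C@H]2C)cc(OC)c1OC
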